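Numbering used throughout: ring B = C5–C10; C10 carries the methyl C14 and the oxirane arm C1–C2; C5 carries the acrolein arm C4(=C15)–C3HO; the lactone is C7–C11(=C13)–C12(=O)–O–C8; in the bicyclic intermediates ring A = C10–C1–C2=C3–C4–C5; β is the face of ring B that bears C14.
Retrosynthetic cuts, in order: oxirane O–C2 (back to a 1,2-diol), C4=C15 and C11=C13 (two Mannich methylenations), reconnection of C2 to C3 as a ring-A alkene, lactone O–C12, the C8 and C9 oxygens, C7–C11 (cross-coupling at an enol triflate), and finally C10–C1 and C5–C4 (Diels–Alder).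
Enabling feature: C10 and C5 are vicinal ring carbons whose two-carbon arms C1–C2 and C4–C3 are the halves of a butadiene severed between C2 and C3, and ring B has para oxygens at C6 and C9, a methyl at C10 and a replaceable group at C7; ring B is therefore 2-methoxy-5-methylbenzoquinone and the arms are a 1-silyloxybutadiene.
Forward order of rings: ring B is bought as the quinone, ring A is closed by the cycloaddition, the γ-lactone is closed after hydroxylation at C8, ring A is opened again by ozonolysis at C2=C3, and the oxirane is closed last.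
Stereochemistry: C10 from the chiral Lewis acid, C1 from the endo transition state, C5 and C7 from equilibration to the trans-fused dione with an equatorial arm, C6 and C9 from hydride attack anti to the axial C10 methyl and to the axial C1 silyloxy group, C8 from enolate hydroxylation on the face free of the two β-axial groups.

Key step: step 2

Assumption: the sense of enantioface selection in step 2 is assigned by analogy with oxazaborolidinium-bound quinones; the (R)-catalyst is written, and its mirror image is to be used without any other change if the first adduct proves to be the antipode.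

Step 1
Reactants: 1 (E)-but-2-enal
Product: 2 (E)-1-(triisopropylsilyloxy)buta-1,3-diene
Conditions: TIPSOTf, Et3N, Et2O, 0 °C to rt
Reagents that add atoms: triisopropylsilyl trifluoromethanesulfonate, CC(C)[Si](C(C)C)(C(C)C)OS(=O)(=O)C(F)(F)F
Why: Silyl dienol ether formation: O-silylation of the enal makes the γ-hydrogens acidic enough for Et3N, and the extended conjugate base should give mainly the (E)-dienyl ether, the only isomer able to reach the s-cis geometry needed in step 2.

Step 2
Reactants: 2 (E)-1-(triisopropylsilyloxy)buta-1,3-diene; 3 2-methoxy-5-methyl-1,4-benzoquinone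
Product: 4 cis-fused cycloadduct 7-methoxy-10β-methyl-1α-(triisopropylsilyloxy)decalin-2,7-diene-6,9-dione (5β-H)
Conditions: (R)-3,3-diphenyl-1-(2-methylphenyl)tetrahydro-1H,3H-pyrrolo[1,2-c][1,3,2]oxazaborole (20 mol%), (CF3SO2)2NH (17 mol%), CH2Cl2, −78 °C
Reagents that add atoms: none
Why: The oxazaborolidinium ion binds O9, the more basic vinylogous-ester oxygen of 3, and so lowers the LUMO of the C10=C5 double bond; the diene then adds in a concerted, asynchronous [4+2] cycloaddition in which its unsubstituted terminus (C4) bonds ahead to C5, the carbon β to the bound carbonyl, and its silyloxy terminus (C1) to C10. The closest known reactions are the Diels–Alder additions of this quinone at its methyl-bearing double bond under monodentate Lewis acids and the oxazaborolidinium-catalysed enantioselective Diels–Alder reactions of unsymmetrical quinones with silyloxydienes. Ring A is closed as a six-membered ring by addition that is suprafacial on both partners, so the C10–C1 and C5–C4 bonds form on one face of ring B and the ring fusion is cis. C10 is fixed by the catalyst, whose aryl group screens one face of the bound enedione; C1 follows from the endo transition state (diene under the C6/C9 enedione) together with the E geometry of 2, which places the silyloxy group anti to the angular methyl; C5 is formed cis to the methyl and is corrected in step 6. The step needs site selectivity, secured by the methoxy group, which deactivates C7=C8 by donation; orientation, secured by binding at O9 and not at O6; and endo and enantioface selectivity, secured by the catalyst at low temperature.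

Step 3
Reactants: 4 cis-fused cycloadduct
Product: 5 cis-fused 7-hydroxy-10β-methyl-1α-(triisopropylsilyloxy)decalin-2,7-diene-6,9-dione (vinylogous acid)
Conditions: 1 M HCl (aq), THF, rt
Reagents that add atoms: water, O
Why: Acid-catalysed hydrolysis of a vinylogous ester (addition of water at C7, loss of methanol) should free the vinylogous acid without enolate chemistry, so the hindered silyl ether and the ring fusion are left alone and no stereocentre is formed.

Step 4
Reactants: 5 cis-fused 7-hydroxy enedione
Product: 6 cis-fused 7-(trifluoromethanesulfonyloxy)-10β-methyl-1α-(triisopropylsilyloxy)decalin-2,7-diene-6,9-dione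
Conditions: Tf2O, pyridine, CH2Cl2, −78 to 0 °C
Reagents that add atoms: trifluoromethanesulfonic anhydride, FC(F)(F)S(=O)(=O)OS(=O)(=O)C(F)(F)F
Why: Enol triflate formation from a vinylogous acid should take place at the unhindered O7, which keeps the enedione conjugation (O9 is screened by the quaternary C10), and turns C7 into a site for oxidative addition.

Step 5
Reactants: 6 cis-fused 7-triflyloxy enedione; 7 tert-butyl bromoacetate
Product: 9 cis-fused 7-(tert-butoxycarbonylmethyl)-10β-methyl-1α-(triisopropylsilyloxy)decalin-2,7-diene-6,9-dione, via Reformatsky reagent 8 (not isolated)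
Conditions: 7, Zn dust (Me3SiCl-activated), THF, rt; then 6, Pd2(dba)3 (2.5 mol%), 2-dicyclohexylphosphino-2′,4′,6′-triisopropylbiphenyl (10 mol%), THF, rt
Reagents that add atoms: none
Why: Negishi-type cross-coupling of a Reformatsky reagent with an enol triflate: zerovalent palladium inserts into the C7–OTf bond of the electron-poor triflate and transmetallation and reductive elimination deliver the acetate carbon to C7 only, which removes the 1,2- versus 1,4-addition ambiguity of a direct displacement at the methoxy stage; no stereocentre is formed and any epimerisation at C5 is levelled in step 6.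

Step 6
Reactants: 9 cis-fused 7-(tert-butoxycarbonylmethyl) enedione
Product: 11 trans-fused 7β-(tert-butoxycarbonylmethyl)-10β-methyl-1α-(triisopropylsilyloxy)decal-2-ene-6,9-dione (5α-H), via kinetic cis-dione 10 (not isolated)
Conditions: Zn dust, AcOH, rt; filter, evaporate; DBU (0.2 equiv), toluene, rt
Reagents that add atoms: none
Why: Zn/AcOH reduction of an ene-1,4-dione saturates only C7=C8, and DBU then equilibrates C5 and C7 through the C6 enolates toward the trans-fused chair in which the C7 arm is equatorial and the C1 silyloxy group is axial and clear of the C9 carbonyl, by analogy with the base-induced cis-to-trans isomerisation of related angular-methyl quinone adducts.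

Step 7
Reactants: 11 trans-fused 6,9-dione
Product: 12 trans-fused 7β-(tert-butoxycarbonylmethyl)-6β-hydroxy-10β-methyl-1α-(triisopropylsilyloxy)decal-2-en-9-one
Conditions: NaBH4, MeOH/CH2Cl2 (1:1), −40 °C
Reagents that add atoms: none
Why: Borohydride reduction under steric approach control: C6, flanked by two CH centres, should react before the neopentyl C9 carbonyl next to quaternary C10, and hydride enters from the α-face because the axial β-trajectory is blocked by the syn-axial C10 methyl (the behaviour of 6-oxo steroids), giving the axial 6β-alcohol, while the tert-butyl ester resists attack by the new alkoxide at low temperature.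

Step 8
Reactants: 12 6β-hydroxy 9-ketone; 13 isobutyric anhydride
Product: 14 trans-fused 7β-(tert-butoxycarbonylmethyl)-6β-isobutyryloxy-10β-methyl-1α-(triisopropylsilyloxy)decal-2-en-9-one
Conditions: 4-(dimethylamino)pyridine (1 equiv), Et3N, CH2Cl2, rt to 40 °C
Reagents that add atoms: none
Why: Nucleophilic-catalysed acyl transfer (Steglich-type acylation via the acylpyridinium ion) esterifies the only hydroxyl, and the configuration at C6 is untouched.

Step 9
Reactants: 14 6β-isobutyryloxy 9-ketone
Product: 16 trans-fused 7β-(tert-butoxycarbonylmethyl)-8α-hydroxy-6β-isobutyryloxy-10β-methyl-1α-(triisopropylsilyloxy)decal-2-en-9-one, via sodium enolate 15 (not isolated)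
Conditions: NaN(SiMe3)2, THF, −78 °C; 2-(phenylsulfonyl)-3-phenyloxaziridine, −78 °C; AcOH quench
Reagents that add atoms: 2-(phenylsulfonyl)-3-phenyloxaziridine, O=S(=O)(c1ccccc1)N1OC1c1ccccc1
Why: Davis oxidation of a ketone enolate: C9 can enolise only toward C8 and the silylamide is too weak to deprotonate the esters, and the oxaziridine should reach C8 from the α-face because the β-face carries two syn-axial groups (the C10 methyl and the 6β-ester), giving the equatorial 8α-hydroxy ketone, which is also the more stable epimer.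

Step 10
Reactants: 16 8α-hydroxy 9-ketone
Product: 17 trans-fused 7β-(tert-butoxycarbonylmethyl)-6β-isobutyryloxy-10β-methyl-1α-(triisopropylsilyloxy)decal-2-ene-8α,9α-diol
Conditions: LiBH(s-Bu)3 (3 equiv), THF, −78 °C; aq NH4Cl
Reagents that add atoms: none
Why: Trialkylborohydride reduction along the equatorial trajectory: the β-approach is the equatorial one and the axial α-path is closed by the syn-axial C1 silyloxy group, so hydride should add from the β-face and give the axial 9α-alcohol cis to O8, the esters being inert at −78 °C.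

Step 11
Reactants: 17 8α,9α-diol tert-butyl ester
Product: 19 trans-fused 12,8α-lactone of the decal-2-ene (9α-hydroxy; 6β-isobutyryloxy; 10β-methyl; 1α-triisopropylsilyloxy; 7α-H; 8β-H), via hydroxy acid 18 (not isolated)
Conditions: CF3CO2H/CH2Cl2 (1:4), 0 °C to rt
Reagents that add atoms: none
Why: Acidolysis of the tert-butyl ester (loss of 2-methylpropene) followed by acid-catalysed lactonisation (5-exo-trig acyl substitution) onto the equatorial 8α-hydroxyl gives the trans-fused γ-lactone, since O6 is acylated and the axial 9α-hydroxyl lies trans to the C7 arm and cannot reach C12; no stereocentre changes.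

Step 12
Reactants: 19 12,8α-lactone; 20 N,N-dimethylmethyleneiminium iodide (Eschenmoser's salt)
Product: 22 11-(dimethylaminomethyl) 12,8α-lactone (C11 epimers), via dilithium alkoxide-enolate 21 (not isolated)
Conditions: LiN(iPr)2 (2.3 equiv), THF, −78 °C; 20, −78 to 0 °C
Reagents that add atoms: none
Why: Mannich aminomethylation of a lactone enolate: the first equivalent of amide base is spent on the 9-hydroxyl, the lactone α-CH2 is more acidic and more accessible than the isobutyrate methine, and the new C11 centre need not be controlled because it becomes trigonal in step 13.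

Step 13
Reactants: 22 11-(dimethylaminomethyl) lactone
Product: 24 11(13)-methylene 12,8α-lactone of the decal-2-ene (9α-hydroxy; 6β-isobutyryloxy; 1α-triisopropylsilyloxy), via ammonium iodide 23 (not isolated)
Conditions: MeI, MeCN, rt; then NaHCO3 (aq), CH2Cl2, rt
Reagents that add atoms: none
Why: Exhaustive N-methylation followed by base-induced β-elimination of trimethylamine (Hofmann-type E1cB elimination) gives the exocyclic α-methylene lactone under conditions too mild to touch the isobutyrate.

Step 14
Reactants: 24 silylated α-methylene lactone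
Product: 25 1α,9α-dihydroxy-6β-isobutyryloxy-10β-methyl-11(13)-methylene 12,8α-lactone of the decal-2-ene
Conditions: HF·pyridine, pyridine, THF, 0 °C to rt
Reagents that add atoms: none
Why: Fluoride-driven cleavage of the silyl ether (formation of the strong Si–F bond) in a buffered acidic medium frees the C1 hydroxyl without conjugate addition to the methylene lactone, and no stereocentre is affected.

Step 15
Reactants: 25 ring-A allylic alcohol
Product: 27 seco tetraol with a (1R)-1,2-dihydroxyethyl group on C10 and a 2-hydroxyethyl group on C5, via dialdehyde 26 (not isolated)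
Conditions: O3, CH2Cl2/MeOH (4:1), Sudan Red 7B, −78 °C; Me2S, −78 °C to rt; evaporate; NaBH(OAc)3, AcOH, THF, 0 °C to rt
Reagents that add atoms: ozone, [O-][O+]=O
Why: Ozonolysis (Criegee mechanism) is directed to the electron-richer cis-disubstituted ring-A alkene, the conjugated exo-methylene reacting much more slowly toward electrophilic ozone and the dye marking the end point, and NaBH(OAc)3 then reduces the two aldehydes but not the enoate, which NaBH4 would reduce in the conjugate sense; C1 keeps its configuration.

Step 16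
Reactants: 27 seco tetraol
Product: 28 seco acetonide with a (4R)-2,2-dimethyl-1,3-dioxolan-4-yl group on C10 and a free 2-hydroxyethyl group on C5
Conditions: 2,2-dimethoxypropane, pyridinium p-toluenesulfonate (cat.), acetone, 0 °C to rt
Reagents that add atoms: 2,2-dimethoxypropane, COC(C)(C)OC
Why: Acid-catalysed transacetalisation closes the five-membered dioxolane on the terminal 1,2-diol, which is favoured over a dioxane across O1 and O9 with its axial methyl and leaves the primary C3 hydroxyl free, any mixed acetal there being lost on work-up.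

Step 17
Reactants: 28 acetonide primary alcohol
Product: 29 seco acetonide aldehyde with a 2-oxoethyl group on C5
Conditions: 2,2,6,6-tetramethylpiperidin-1-oxyl (10 mol%), PhI(OAc)2, CH2Cl2, rt
Reagents that add atoms: none
Why: Oxoammonium (TEMPO) oxidation is selective for the unhindered primary alcohol over the hindered axial 9-hydroxyl and stops at the aldehyde in the absence of water, and the aldehyde cannot form a lactol with O9 because the C5 arm (β) and O9 (α) are trans.

Step 18
Reactants: 29 acetonide aldehyde; 20 N,N-dimethylmethyleneiminium iodide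
Product: 31 seco acetonide with a 3-oxoprop-1-en-2-yl group on C5, via Mannich base 30 (not isolated)
Conditions: 20 (3 equiv), Et3N, CH2Cl2, rt
Reagents that add atoms: none
Why: Mannich reaction of the aldehyde with the iminium salt followed by spontaneous β-elimination of dimethylamine (α-methylenation of an aldehyde) gives the 2-substituted acrolein, the excess iminium salt capturing the liberated dimethylamine as its aminal so that it does not add to the methylene lactone.

Step 19
Reactants: 31 acrolein acetonide
Product: 32 seco diol with a (1R)-1,2-dihydroxyethyl group on C10 and a 3-oxoprop-1-en-2-yl group on C5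
Conditions: AcOH/H2O (4:1), 40 °C
Reagents that add atoms: none
Why: Acid-catalysed hydrolysis of the terminal dioxolane in aqueous acetic acid should leave the ester, the lactone and both Michael acceptors untouched and does not affect C1.

Step 20
Reactants: 32 seco diol
Product: 34 CNP0496100.1, via primary tosylate 33 (not isolated)
Conditions: TsCl, Et3N, Bu2SnO (2 mol%), CH2Cl2, 0 °C to rt; then DBU, 0 °C
Reagents that add atoms: none
Why: Stannylene-directed sulfonylation picks the primary hydroxyl of the 1,2-diol and intramolecular Williamson etherification (3-exo-tet displacement by the C1 alkoxide formed with a non-nucleophilic amidine base) closes the oxirane at C2, so the C1–O bond is never broken and C1 keeps its R configuration.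

Compound list
1 | (E)-but-2-enal (crotonaldehyde) | C/C=C/C=O | starting material
2 | (E)-1-(triisopropylsilyloxy)buta-1,3-diene | C=C/C=C/O[Si](C(C)C)(C(C)C)C(C)C | intermediate
3 | 2-methoxy-5-methyl-1,4-benzoquinone | COC1=CC(=O)C(C)=CC1=O | starting material
4 | cis-fused cycloadduct: 7-methoxy-10β-methyl-1α-(triisopropylsilyloxy)decalin-2,7-diene-6,9-dione, 5β-H | C1=C(OC)C(=O)[C@H]2[C@](C)([C@@H](O[Si](C(C)C)(C(C)C)C(C)C)C=CC2)C1=O | intermediate
5 | cis-fused 7-hydroxy-10β-methyl-1α-(triisopropylsilyloxy)decalin-2,7-diene-6,9-dione (vinylogous acid) | C1=C(O)C(=O)[C@H]2[C@](C)([C@@H](O[Si](C(C)C)(C(C)C)C(C)C)C=CC2)C1=O | intermediate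
6 | cis-fused 7-(trifluoromethanesulfonyloxy)-10β-methyl-1α-(triisopropylsilyloxy)decalin-2,7-diene-6,9-dione | C1=C(OS(=O)(=O)C(F)(F)F)C(=O)[C@H]2[C@](C)([C@@H](O[Si](C(C)C)(C(C)C)C(C)C)C=CC2)C1=O | intermediate
7 | tert-butyl bromoacetate | CC(C)(C)OC(=O)CBr | starting material
8 | tert-butyl (bromozincio)acetate (Reformatsky reagent) | CC(C)(C)OC(=O)C[Zn]Br | intermediate
9 | cis-fused 7-(tert-butoxycarbonylmethyl)-10β-methyl-1α-(triisopropylsilyloxy)decalin-2,7-diene-6,9-dione | C1=C(CC(=O)OC(C)(C)C)C(=O)[C@H]2[C@](C)([C@@H](O[Si](C(C)C)(C(C)C)C(C)C)C=CC2)C1=O | intermediate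
10 | cis-fused (5β-H) 7-(tert-butoxycarbonylmethyl)-10β-methyl-1α-(triisopropylsilyloxy)decal-2-ene-6,9-dione, C7 epimers | C1C(CC(=O)OC(C)(C)C)C(=O)[C@H]2[C@](C)([C@@H](O[Si](C(C)C)(C(C)C)C(C)C)C=CC2)C1=O | intermediate
11 | trans-fused (5α-H) 7β-(tert-butoxycarbonylmethyl)-10β-methyl-1α-(triisopropylsilyloxy)decal-2-ene-6,9-dione | C1[C@@H](CC(=O)OC(C)(C)C)C(=O)[C@@H]2[C@](C)([C@@H](O[Si](C(C)C)(C(C)C)C(C)C)C=CC2)C1=O | intermediate
12 | trans-fused 7β-(tert-butoxycarbonylmethyl)-6β-hydroxy-10β-methyl-1α-(triisopropylsilyloxy)decal-2-en-9-one | C1[C@@H](CC(=O)OC(C)(C)C)[C@@H](O)[C@@H]2[C@](C)([C@@H](O[Si](C(C)C)(C(C)C)C(C)C)C=CC2)C1=O | intermediate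
13 | isobutyric anhydride (2-methylpropanoic anhydride) | CC(C)C(=O)OC(=O)C(C)C | starting material
14 | trans-fused 7β-(tert-butoxycarbonylmethyl)-6β-isobutyryloxy-10β-methyl-1α-(triisopropylsilyloxy)decal-2-en-9-one | C1[C@@H](CC(=O)OC(C)(C)C)[C@@H](OC(=O)C(C)C)[C@@H]2[C@](C)([C@@H](O[Si](C(C)C)(C(C)C)C(C)C)C=CC2)C1=O | intermediate
15 | sodium 8-en-9-olate of 14 | [Na+].C1[C@@H](CC(=O)OC(C)(C)C)[C@@H](OC(=O)C(C)C)[C@@H]2[C@](C)([C@@H](O[Si](C(C)C)(C(C)C)C(C)C)C=CC2)C=1[O-] | intermediate
16 | 8α-hydroxy derivative of 14 (equatorial α-ketol) | O[C@@H]1[C@@H](CC(=O)OC(C)(C)C)[C@@H](OC(=O)C(C)C)[C@@H]2[C@](C)([C@@H](O[Si](C(C)C)(C(C)C)C(C)C)C=CC2)C1=O | intermediate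
17 | trans-fused 7β-(tert-butoxycarbonylmethyl)-6β-isobutyryloxy-10β-methyl-1α-(triisopropylsilyloxy)decal-2-ene-8α,9α-diol | O[C@@H]1[C@@H](CC(=O)OC(C)(C)C)[C@@H](OC(=O)C(C)C)[C@@H]2[C@](C)([C@@H](O[Si](C(C)C)(C(C)C)C(C)C)C=CC2)[C@@H]1O | intermediate
18 | carboxylic acid of 17 (7β-carboxymethyl 8α,9α-diol) | O[C@@H]1[C@@H](CC(=O)O)[C@@H](OC(=O)C(C)C)[C@@H]2[C@](C)([C@@H](O[Si](C(C)C)(C(C)C)C(C)C)C=CC2)[C@@H]1O | intermediate
19 | trans-fused 12,8α-lactone of the decal-2-ene: 9α-hydroxy, 6β-isobutyryloxy, 10β-methyl, 1α-triisopropylsilyloxy, 7α-H, 8β-H | C1C(=O)O[C@@H]2[C@@H]1[C@@H](OC(=O)C(C)C)[C@@H]3[C@](C)([C@@H](O[Si](C(C)C)(C(C)C)C(C)C)C=CC3)[C@@H]2O | intermediate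
20 | N,N-dimethylmethyleneiminium iodide (Eschenmoser's salt) | C=[N+](C)C.[I-] | starting material
21 | dilithium salt of 19 (9-alkoxide and C11=C12 lactone enolate) | [Li+].[Li+].C1=C([O-])O[C@@H]2[C@@H]1[C@@H](OC(=O)C(C)C)[C@@H]3[C@](C)([C@@H](O[Si](C(C)C)(C(C)C)C(C)C)C=CC3)[C@@H]2[O-] | intermediate
22 | 11-(dimethylaminomethyl) derivative of 19, C11 epimers | CN(C)CC1C(=O)O[C@@H]2[C@@H]1[C@@H](OC(=O)C(C)C)[C@@H]3[C@](C)([C@@H](O[Si](C(C)C)(C(C)C)C(C)C)C=CC3)[C@@H]2O | intermediate
23 | 11-(trimethylammoniomethyl) lactone iodide, C11 epimers | C[N+](C)(C)CC1C(=O)O[C@@H]2[C@@H]1[C@@H](OC(=O)C(C)C)[C@@H]3[C@](C)([C@@H](O[Si](C(C)C)(C(C)C)C(C)C)C=CC3)[C@@H]2O.[I-] | intermediate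
24 | 11(13)-methylene 12,8α-lactone of the decal-2-ene: 9α-hydroxy, 6β-isobutyryloxy, 10β-methyl, 1α-triisopropylsilyloxy | C=C1C(=O)O[C@@H]2[C@@H]1[C@@H](OC(=O)C(C)C)[C@@H]3[C@](C)([C@@H](O[Si](C(C)C)(C(C)C)C(C)C)C=CC3)[C@@H]2O | intermediate
25 | 1α,9α-dihydroxy analogue of 24 (silyl group removed) | C=C1C(=O)O[C@@H]2[C@@H]1[C@@H](OC(=O)C(C)C)[C@@H]3[C@](C)([C@@H](O)C=CC3)[C@@H]2O | intermediate
26 | seco dialdehyde: ring B with 6β-isobutyryloxy, 9α-hydroxy, 10β-methyl and the trans-fused 11(13)-methylene 12,8α-lactone; (1R)-1-hydroxy-2-oxoethyl on C10 (α), 2-oxoethyl on C5 (β) | C=C1C(=O)O[C@@H]2[C@@H]1[C@@H](OC(=O)C(C)C)[C@@H](CC=O)[C@](C)([C@@H](O)C=O)[C@@H]2O | intermediate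
27 | seco tetraol: same ring B and lactone; (1R)-1,2-dihydroxyethyl on C10, 2-hydroxyethyl on C5 | C=C1C(=O)O[C@@H]2[C@@H]1[C@@H](OC(=O)C(C)C)[C@@H](CCO)[C@](C)([C@@H](O)CO)[C@@H]2O | intermediate
28 | seco acetonide alcohol: (4R)-2,2-dimethyl-1,3-dioxolan-4-yl on C10, 2-hydroxyethyl on C5 | C=C1C(=O)O[C@@H]2[C@@H]1[C@@H](OC(=O)C(C)C)[C@@H](CCO)[C@](C)([C@@H]3COC(C)(C)O3)[C@@H]2O | intermediate
29 | seco acetonide aldehyde: dioxolane on C10, 2-oxoethyl on C5 | C=C1C(=O)O[C@@H]2[C@@H]1[C@@H](OC(=O)C(C)C)[C@@H](CC=O)[C@](C)([C@@H]3COC(C)(C)O3)[C@@H]2O | intermediate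
30 | Mannich base of 29: 1-(dimethylamino)-3-oxopropan-2-yl on C5, C4 epimers | C=C1C(=O)O[C@@H]2[C@@H]1[C@@H](OC(=O)C(C)C)[C@@H](C(CN(C)C)C=O)[C@](C)([C@@H]3COC(C)(C)O3)[C@@H]2O | intermediate
31 | seco acrolein acetonide: dioxolane on C10, 3-oxoprop-1-en-2-yl on C5 | C=C1C(=O)O[C@@H]2[C@@H]1[C@@H](OC(=O)C(C)C)[C@@H](C(=C)C=O)[C@](C)([C@@H]3COC(C)(C)O3)[C@@H]2O | intermediate
32 | seco diol: (1R)-1,2-dihydroxyethyl on C10, 3-oxoprop-1-en-2-yl on C5 | C=C1C(=O)O[C@@H]2[C@@H]1[C@@H](OC(=O)C(C)C)[C@@H](C(=C)C=O)[C@](C)([C@@H](O)CO)[C@@H]2O | intermediate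
33 | primary tosylate of 32: (1R)-1-hydroxy-2-(p-toluenesulfonyloxy)ethyl on C10 | C=C1C(=O)O[C@@H]2[C@@H]1[C@@H](OC(=O)C(C)C)[C@@H](C(=C)C=O)[C@](C)([C@@H](O)COS(=O)(=O)c3ccc(C)cc3)[C@@H]2O | intermediate
34 | CNP0496100.1: ring B with 6β-isobutyryloxy, 9α-hydroxy, 10β-methyl, 5α-H, trans-fused 11(13)-methylene 12,8α-lactone (7α-H, 8β-H), (2R)-oxiran-2-yl on C10 and 3-oxoprop-1-en-2-yl on C5 | C=C1C(=O)O[C@@H]2[C@@H]1[C@@H](OC(=O)C(C)C)[C@@H](C(=C)C=O)[C@](C)([C@@H]1CO1)[C@@H]2O | target

Total step count: 20.
Longest linear sequence: 20 steps, from 1 to 34; the quinone 3 and the other bought compounds enter without steps of their own.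

Steps most likely to fail

Step 2. The catalyst sits at O9 on the C8–H side, some distance from the reacting C10=C5 bond, so enantioface discrimination may be weak; its residual Brønsted acidity may also desilylate the diene before cycloaddition. The fallback sets out from 2 and 3. BF3·OEt2 (20 mol%, CH2Cl2, −78 °C), a monodentate Lewis acid that should give the same orientation, is expected to give the racemic endo adduct, that is 4 together with the mirror-image cycloadduct F1. Hydrolysis as in step 3 then gives 5 mixed with the mirror-image hydroxy-enedione F2. Because this compound is a vinylogous carboxylic acid it can be resolved classically: crystallisation with 1-phenylethylamine of the appropriate handedness should separate the 1-phenylethylammonium salt of 5 F3 from the diastereomeric salt of the antipode F4 (the amine enantiomer whose salt with 5 crystallises is chosen by trial). Dilute HCl frees 5, where the route is rejoined.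

Step 5. Direct attack of the zinc enolate on the C6 carbonyl of the very electrophilic triflate may outrun the palladium cycle, or the triflate may break down under the basic reagent. The fallback sets out from 6. The sodium salt of tert-butyl methyl malonate (NaH, THF, 0 °C), a soft stabilised carbanion, should displace triflate by conjugate addition–elimination at C7 and give the C7 malonate enedione F5. Zn/AcOH as in step 6 then gives the saturated malonate dione F6. Krapcho dealkoxycarbonylation (LiCl, wet DMSO, 130 °C) removes only the methyl ester carboxyl and leaves the kinetic dione 10, which the DBU treatment of step 6 turns into 11, where the route is rejoined.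

Step 20. The C1 alkoxide, or already the free diol of step 19, may add to the neighbouring acrolein and tie itself up as a six-membered lactol or oxa-Michael ring instead of closing the oxirane, and the base may isomerise the enal. The fallback sets out from 28 and closes the oxirane before any aldehyde exists. TBDPSCl and imidazole in CH2Cl2 silylate the primary hydroxyl to the silyl ether acetonide F7, and AcOH/H2O removes the acetonide to give the diol silyl ether F8. TsCl, Et3N and Bu2SnO give the primary tosylate F9, which DBU closes to the oxirane silyl ether F10. Bu4NF buffered with AcOH frees the epoxy alcohol F11, and the TEMPO/PhI(OAc)2 oxidation of step 17 gives the epoxy aldehyde F12. Treatment with 20 and Et3N as in step 18, through the epoxy Mannich base F13, then installs the methylene and gives 34 directly.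

Further compounds
F1 | step 2 | mirror-image cycloadduct (enantiomer of 4) | C1=C(OC)C(=O)[C@@H]2[C@@](C)([C@H](O[Si](C(C)C)(C(C)C)C(C)C)C=CC2)C1=O
F2 | step 2 | mirror-image hydroxy-enedione (enantiomer of 5) | C1=C(O)C(=O)[C@@H]2[C@@](C)([C@H](O[Si](C(C)C)(C(C)C)C(C)C)C=CC2)C1=O
F3 | step 2 | 1-phenylethylammonium salt of 5 (one amine enantiomer, drawn here and in F4 without its configuration) | C1=C([O-])C(=O)[C@H]2[C@](C)([C@@H](O[Si](C(C)C)(C(C)C)C(C)C)C=CC2)C1=O.CC([NH3+])c1ccccc1
F4 | step 2 | 1-phenylethylammonium salt of the antipode of 5 | C1=C([O-])C(=O)[C@@H]2[C@@](C)([C@H](O[Si](C(C)C)(C(C)C)C(C)C)C=CC2)C1=O.CC([NH3+])c1ccccc1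
F5 | step 5 | C7 malonate enedione: cis-fused 7-[(tert-butoxycarbonyl)(methoxycarbonyl)methyl] analogue of 9 | C1=C(C(C(=O)OC)C(=O)OC(C)(C)C)C(=O)[C@H]2[C@](C)([C@@H](O[Si](C(C)C)(C(C)C)C(C)C)C=CC2)C1=O
F6 | step 5 | saturated malonate dione (C7=C8 reduced, C7 epimers) | C1C(C(C(=O)OC)C(=O)OC(C)(C)C)C(=O)[C@H]2[C@](C)([C@@H](O[Si](C(C)C)(C(C)C)C(C)C)C=CC2)C1=O
F7 | step 20 | silyl ether acetonide: 28 with a 2-(tert-butyldiphenylsilyloxy)ethyl group on C5 | C=C1C(=O)O[C@@H]2[C@@H]1[C@@H](OC(=O)C(C)C)[C@@H](CCO[Si](c3ccccc3)(c4ccccc4)C(C)(C)C)[C@](C)([C@@H]3COC(C)(C)O3)[C@@H]2O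
F8 | step 20 | diol silyl ether: (1R)-1,2-dihydroxyethyl on C10, silyloxyethyl on C5 | C=C1C(=O)O[C@@H]2[C@@H]1[C@@H](OC(=O)C(C)C)[C@@H](CCO[Si](c3ccccc3)(c4ccccc4)C(C)(C)C)[C@](C)([C@@H](O)CO)[C@@H]2O
F9 | step 20 | primary tosylate of F8 | C=C1C(=O)O[C@@H]2[C@@H]1[C@@H](OC(=O)C(C)C)[C@@H](CCO[Si](c3ccccc3)(c4ccccc4)C(C)(C)C)[C@](C)([C@@H](O)COS(=O)(=O)c3ccc(C)cc3)[C@@H]2O
F10 | step 20 | oxirane silyl ether: (2R)-oxiran-2-yl on C10, silyloxyethyl on C5 | C=C1C(=O)O[C@@H]2[C@@H]1[C@@H](OC(=O)C(C)C)[C@@H](CCO[Si](c3ccccc3)(c4ccccc4)C(C)(C)C)[C@](C)([C@@H]3CO3)[C@@H]2O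
F11 | step 20 | epoxy alcohol: (2R)-oxiran-2-yl on C10, 2-hydroxyethyl on C5 | C=C1C(=O)O[C@@H]2[C@@H]1[C@@H](OC(=O)C(C)C)[C@@H](CCO)[C@](C)([C@@H]3CO3)[C@@H]2O
F12 | step 20 | epoxy aldehyde: (2R)-oxiran-2-yl on C10, 2-oxoethyl on C5 | C=C1C(=O)O[C@@H]2[C@@H]1[C@@H](OC(=O)C(C)C)[C@@H](CC=O)[C@](C)([C@@H]3CO3)[C@@H]2O
F13 | step 20 | epoxy Mannich base: (2R)-oxiran-2-yl on C10, 1-(dimethylamino)-3-oxopropan-2-yl on C5 (C4 epimers) | C=C1C(=O)O[C@@H]2[C@@H]1[C@@H](OC(=O)C(C)C)[C@@H](C(CN(C)C)C=O)[C@](C)([C@@H]3CO3)[C@@H]2O
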